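All constants are invented; what happens was integrated by code.

I followed the coupling partner.

solid substrate 0.10 M; coupling partner 0.0600 M; time 25 h

    solid substrate ⇌ starting material, rate k1*(cs1 - [starting material]) while solid is left; crystals form when [starting material] > cs1 (cs1 = 46 mM, k1 = 0.045 /min)
    target ⇌ isomer of the product (K2 = 0.86, k2 = 0.011 /min)
    adduct ⇌ target (K3 = 0.39, k3 = 0.027 /min)
    starting material + coupling partner ⇌ adduct (K4 = 21 /M, k4 = 0.85 /M/min)

* at 25 h, what has stopped the reaction, if anything has (for what has run out or reacted, a solid counts together with what of it has only dissolved) (forward and back rates have come level / it is still moving / the coupling partner has run out first / all of the solid substrate has reacted)
* amount of target at 25 h, in percent of the solid substrate charged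

- as a solid, counted per litre of solution: solid substrate
- at the start none of the solid substrate is in solution
- what has only dissolved of solid substrate counts as not reacted
- the reaction counts as stopped when no species that holds the solid substrate changes by six tenths of a point or more over the second half of the time
- run time (flask): 25 h

For the end of this flask, with solid still left, I took dissolved starting material to stand at its solubility, 46.0% of the solid charge. I assumed that first and tested it afterwards. Dissolution had a half-life of 15.4 min. The partner's half-life by step 4, pseudo-first-order at that level, was 0.295 h, and the relaxation half-lives were 0.120 h for adduct and target and 0.486 h for target and isomer of the product. I took each step as level, because these times are far shorter than the run.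

Per part of free partner, step 4 then gave 0.966 parts of adduct, step 3 0.377 of target, and step 2 0.324 of isomer of the product. This split the partner charge as follows:

- free partner: 37.5%
- adduct: 36.2%
- target: 14.1%
- isomer of the product: 12.1%

The first row tested my assumption. The other 62.5% of the partner was bound, which took 37.5% of the solid charge. Adding what was dissolved left 16.5% as solid, so the assumption stood. The free-partner row, 37.5%, also showed that the partner had not run out.

The target row gave the rule, target's share of the partner: the part of the partner charge that ends as target while solid is left. The partner charge is 60.0% of the solid charge, so I expected 8.48% of target, and for the stop, forward and back rates have come level.

The forecast said forward and back rates have come level and 8.5%, noting “neither has run out”.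

The simulation gave forward and back rates have come level and 8.48%.

Against the partner charge, that target is 14.1%, with 16.5% of the solid left. The forecast's target figure would fail with another partner charge: target had moved by 5 points at 0.0246 M and at 0.100 M. The neighbour flask charged with 0.024 M of coupling partner lies just below the lower value. I applied the same share there and expected 3.39% of target, with 39.0% of the solid left. That neighbour flask kept 39.0% as solid and gave 3.39% of target.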